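**Plan**

1. Retrosynthetic cuts, in order: the ester bond between O3 and the angeloyl carbonyl; the two β C–O bonds at C3 and C4, which leads back to a C3=C4 alkene; last the ring-fusion bond C5–C10.
2. Enabling feature (eudesmane numbering; ring A = C1, C2, C3, C4, C5, C10; ring B = C5, C6, C7, C8, C9, C10; β = face of C14): without C5–C10 the two rings merge into one ten-membered ring that still carries the C8 ketone, the C7=C11 isopropylidene, C14 on C10 and C15 on C4. This is achiral (E,E)-germacrone, whose C1=C10 and C4=C5 alkenes lie across the ring from each other with C5 next to C10.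
3. Forward: a protonation-initiated cyclase closes rings A and B together through the single bond C5–C10 and leaves C3=C4. That alkene is then dioxygenated cis on the β face as the 3-hydroxy 4-acetate, and O3 is angeloylated last.
4. Stereochemistry: the trans fusion follows from the E,E geometry, and the absolute sense of C5 and C10 from the enzyme's choice of one mirror-image fold. C3 and C4 come from substrate-controlled Woodward chemistry steered by the axial C14 methyl, and the Z alkene is bought with angelic acid.

Key step: step 1

Remark on the chemistry: the two mirror-image crossed conformers of germacrone are assumed to interconvert faster than enzymatic turnover at 30 °C, and a cyclase variant with the required fold and base placement is assumed to be obtainable by directed evolution. α and β refer to the usual eudesmane drawing, with C14 β.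

**Route**

Step 1
Reactants: 1 germacrone, (3E,7E)-3,7-dimethyl-10-(propan-2-ylidene)cyclodeca-3,7-dien-1-one
Product: 3 (5R,10R)-eudesma-3,7(11)-dien-8-one (trans-fused; 5α-H; 10β-methyl), via tertiary C4 eudesmyl cation 2 (not isolated)
Conditions: evolved squalene-hopene cyclase variant (E. coli whole cells or lysate), citrate buffer (citric acid/NaOH) pH 6.0, 0.2% Triton X-100, 30 °C
Reagents that add atoms: none
Why: Proposed new method: the aspartic acid of the DXDD motif protonates C1 of the C1=C10 alkene in the bound crossed conformer, the C10 cation is captured across the ring by C5 of the C4=C5 alkene, and a pocket base removes the axial 3α-H of cation 2 to leave C3=C4; the closest known reaction types are the Brønsted-acid cyclisation of non-natural linear terpenoids by engineered squalene-hopene cyclases and the acid-promoted transannular cyclisation of germacrone to racemic eudesmadienones, but closure of a preformed ten-membered ring with selection of one conformer has not been shown for this enzyme class. The one new bond C5–C10 closes ring A in a 6-endo-trig mode, because the attacking C4=C5 bond ends up inside that ring, and ring B in a 6-exo-trig mode. C5 and C10 are set relative to each other by anti addition across the two E alkenes held parallel in the chair-chair fold, which can only give the trans-decalin with H5 anti to C14. Their absolute sense (5R,10R) has to come from the enzyme, which must bind and protonate only one of the two interconverting mirror-image conformers of the achiral substrate, a dynamic kinetic selection. The step also needs site selectivity: the electron-poor C7=C11 enone alkene stays out and protonation at C5 opens no productive ring, both secured by the substrate, whereas loss of H3 in preference to H15, H5 or water capture must be enforced by the position of the base and a dry pocket.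

Step 2
Reactants: 3 (5R,10R)-eudesma-3,7(11)-dien-8-one
Product: 6 (3S,4R,5R,10R)-3-hydroxy-8-oxoeudesm-7(11)-en-4-yl acetate (3β-hydroxy; 4β-acetoxy), via 3α-iodo 4β-acetate 4 (not isolated), via β-face acetoxonium ion 5 (not isolated)
Conditions: I2 (1.05 equiv), AgOAc (2.2 equiv), AcOH, 20 °C, dark; then H2O (1.5 equiv) in AcOH, 80 °C
Reagents that add atoms: silver acetate, CC(=O)[O-].[Ag+]; water, O
Why: Woodward cis-hydroxylation (the wet variant of the Prévost reaction) should place iodine on the open α face of C3=C4, let acetate open the iodonium ion at the tertiary C4 from the β face in the trans-diaxial sense to give 4, let the axial 4β-acetate displace the antiperiplanar 3α-iodide with silver assistance to give acetoxonium ion 5, and let water open 5 through its orthoacid to the axial ester and equatorial alcohol, so that C3 (S) and C4 (R) both carry oxygen on the face of C14 with the acetyl group on the tertiary O4, while the electron-poor C7=C11 alkene is not attacked by iodine.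

Step 3
Reactants: 6 (3S,4R,5R,10R)-3-hydroxy-8-oxoeudesm-7(11)-en-4-yl acetate; 7 angelic acid, (Z)-2-methylbut-2-enoic acid
Product: 9 (3S,4R,5R,10R)-4-acetoxy-8-oxoeudesm-7(11)-en-3-yl (Z)-2-methylbut-2-enoate (3β-angeloyloxy; 4β-acetoxy; 5α-H; 10β-methyl), via angelic 2,4,6-trichlorobenzoic anhydride 8 (not isolated)
Conditions: 7, 2,4,6-trichlorobenzoyl chloride, Et3N, toluene, 20 °C; then 6, toluene, 80 °C, no DMAP
Reagents that add atoms: none
Why: Yamaguchi esterification, in which the equatorial 3β-hydroxyl attacks the angeloyl carbonyl of mixed anhydride 8 because the trichlorobenzoyl carbonyl is shielded by its two ortho chlorines, and running the acyl transfer in toluene without DMAP avoids the reversible conjugate addition that turns angelates into tiglates, so the Z geometry of 7 and all four stereocentres are carried over unchanged.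

**Compound list**

1 | germacrone, (3E,7E)-3,7-dimethyl-10-(propan-2-ylidene)cyclodeca-3,7-dien-1-one | C/C1=C\CC(=C(C)C)C(=O)C/C(C)=C/CC1 | starting material
2 | 8-oxo-5α,10β-eudesm-7(11)-en-4-yl cation, tertiary cation at C4, not isolated | C[C+]1CCC[C@]2(C)CC(=O)C(=C(C)C)C[C@H]21 | intermediate
3 | (5R,10R)-eudesma-3,7(11)-dien-8-one | CC1=CCC[C@]2(C)CC(=O)C(=C(C)C)C[C@H]21 | intermediate
4 | (3R,4R,5R,10R)-3-iodo-8-oxoeudesm-7(11)-en-4-yl acetate (3α-iodo, 4β-acetoxy), not isolated | I[C@@H]1CC[C@]2(C)CC(=O)C(=C(C)C)C[C@H]2[C@@]1(C)OC(C)=O | intermediate
5 | 2-methyl-1,3-dioxolan-2-ylium ion cis-fused to C3 and C4 on the β face (acetate counter-ion), not isolated | O3[C@H]1CC[C@]2(C)CC(=O)C(=C(C)C)C[C@H]2[C@@]1(C)O[C+]3C | intermediate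
6 | (3S,4R,5R,10R)-3-hydroxy-8-oxoeudesm-7(11)-en-4-yl acetate | O[C@H]1CC[C@]2(C)CC(=O)C(=C(C)C)C[C@H]2[C@@]1(C)OC(C)=O | intermediate
7 | angelic acid, (Z)-2-methylbut-2-enoic acid | C/C=C(/C)C(=O)O | starting material
8 | angelic 2,4,6-trichlorobenzoic anhydride, not isolated | C/C=C(/C)C(=O)OC(=O)c1c(Cl)cc(Cl)cc1Cl | intermediate
9 | (3S,4R,5R,10R)-4-acetoxy-8-oxoeudesm-7(11)-en-3-yl (Z)-2-methylbut-2-enoate, CNP0141494.2 | C/C=C(/C)C(=O)O[C@H]1CC[C@]2(C)CC(=O)C(=C(C)C)C[C@H]2[C@@]1(C)OC(C)=O | target

**Totals**

Total step count: 3. Longest linear sequence: 3 steps (1 to 3 to 6 to 9).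

**Steps most likely to fail**

Step 1. The enzyme may discriminate poorly between the two mirror-image folds, or the C4 cation may be quenched through other channels (loss of H15 or H5, water capture); either would erode enantiomeric purity and the position of the ring A alkene. The fallback gives up enzymatic control and uses known chemistry. It sets out from 1: acid-promoted transannular cyclisation (TsOH·H2O or BF3·OEt2 in CH2Cl2 at low temperature) should give the racemic dienone F1 together with its double-bond isomers. These isomers are removed on AgNO3-impregnated silica, and preparative chromatography on a chiral stationary phase (SFC) separates the enantiomers. The fallback comes back to the route at 3.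

Step 2. The orthoacid may open toward the other oxygen, or the acetyl group may drift from the tertiary O4 to the secondary O3, with partial second acetylation in hot acetic acid; any of these would blur the position of the acetate. The fallback reverses the order of acylation. It sets out from 6 as obtained crude, whatever its acetate distribution: methanolysis (K2CO3, MeOH, 20 °C) gives the 3β,4β-diol F2. Yamaguchi angeloylation with 7 through 8 under the conditions of step 3 should acylate only the secondary equatorial hydroxyl to give the 3-angelate 4-ol F3. Acetylation of the tertiary axial hydroxyl with Ac2O and catalytic Sc(OTf)3 in MeCN at −20 °C comes back to the route at 9.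

Step 3. The Z double bond may isomerise to the tiglate during the slow acyl transfer to a hindered alcohol, and the neighbouring acetate may migrate under prolonged heating with amine base. The fallback builds the Z alkene on the ester and does not transfer it. It sets out from 6: esterification with 2-[bis(2,2,2-trifluoroethoxy)phosphoryl]propanoic acid (EDC·HCl, catalytic DMAP, CH2Cl2, 0 °C) gives the phosphonate ester F4, a mixture of epimers at the phosphonate carbon that is of no consequence. Still–Gennari olefination (KN(SiMe3)2, 18-crown-6, THF, −78 °C, then acetaldehyde) should form the Z-trisubstituted alkene and comes back to the route at 9.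

**Further compounds**

F1 | step 1 | racemic trans-fused eudesma-3,7(11)-dien-8-one (3 together with its enantiomer) | CC1=CCC[C@]2(C)CC(=O)C(=C(C)C)C[C@H]21.CC1=CCC[C@@]2(C)CC(=O)C(=C(C)C)C[C@@H]21
F2 | step 2 | (3S,4R,5R,10R)-3,4-dihydroxyeudesm-7(11)-en-8-one | O[C@H]1CC[C@]2(C)CC(=O)C(=C(C)C)C[C@H]2[C@@]1(C)O
F3 | step 2 | (3S,4R,5R,10R)-4-hydroxy-8-oxoeudesm-7(11)-en-3-yl (Z)-2-methylbut-2-enoate | C/C=C(/C)C(=O)O[C@H]1CC[C@]2(C)CC(=O)C(=C(C)C)C[C@H]2[C@@]1(C)O
F4 | step 3 | (3S,4R,5R,10R)-4-acetoxy-8-oxoeudesm-7(11)-en-3-yl 2-[bis(2,2,2-trifluoroethoxy)phosphoryl]propanoate | CC(C(=O)O[C@H]1CC[C@]2(C)CC(=O)C(=C(C)C)C[C@H]2[C@@]1(C)OC(C)=O)P(=O)(OCC(F)(F)F)OCC(F)(F)F
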